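Readings and results were computed for an exercise, noise included.

If the three runs are written as fractions of their charge, they nearly overlay, so a hand reckoning with two times can stand in for a fit.

| flask | starting material | free catalyst | time |
|---|---|---|---|
| Tuesday's | 0.0800 M | 4.00 × 10⁻⁴ M |  |
| Saturday's | 0.0320 M | 4.00 × 10⁻⁴ M |  |
| Thursday's | 0.160 M | 4.00 × 10⁻⁴ M |  |
| Sunday's | 0.370 M | 4.00 × 10⁻⁴ M | 47 min |

| run | time / min | [target] / M |
|---|---|---|
| Tuesday's run | 1.9 | 0.0033 |
| Tuesday's run | 4.2 | 0.0086 |
| Tuesday's run | 9.4 | 0.0134 |
| Tuesday's run | 21 | 0.0236 |
| Tuesday's run | 47 | 0.0290 |
| Saturday's run | 1.9 | 0.0014 |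
| Saturday's run | 4.2 | 0.0034 |
| Saturday's run | 9.4 | 0.0075 |
| Saturday's run | 21 | 0.0091 |
| Saturday's run | 47 | 0.0119 |
| Thursday's run | 1.9 | 0.0082 |
| Thursday's run | 4.2 | 0.0142 |
| Thursday's run | 9.4 | 0.0272 |
| Thursday's run | 21 | 0.0443 |
| Thursday's run | 47 | 0.0564 |

(standard deviation of a reading: 8 × 10⁻⁴ M)

- Overall: starting material -> target, with free catalyst as catalyst.
- Constant volume, constant temperature.
- What is held in complexes is read along with the free species.
- An order is taken over about fifteen percent of the charge, up and down.

- order of the initial rate in [starting material], near the charge of the Tuesday's run, the rate being that where two percent of its starting material are target (one fixed amount of target, the same in the runs compared)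
- target in the Sunday's run at 47 min, as a share of the starting material charged

At 47 min, Saturday's run stands at 37.2%, Tuesday's at 36.2% and Thursday's at 35.2%. So I take the order as just under one. I call the logarithm of one over the fraction unturned the depth, because a pseudo-first-order flask deepens at a steady pace. Pooled over the three runs, the depth does not keep that pace:

depth at 9.4 min, 21 min, 47 min: 0.195, 0.333, 0.443

earlier pace 0.0119 min⁻¹, later pace 0.00423 min⁻¹

fading time 18.1 min, the time in which the pace falls by a factor of e

conversion time, one over the pace at the start: 36.3 min

The fading time is shorter than the conversion time, so if the fading goes on, the share levels off near 39.3%. Charge enters as a small correction, taken from Saturday's and Thursday's shares: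

Sunday's share = 34.2%

That correction is less than the scatter of Saturday's share, so the trend with charge is unresolved and my figure is a rough estimate. The forecast gives 0.96 and 33.5%, a share slightly lower than mine, and argues: “Equal fractional conversion at equal times means the rate is essentially first order in starting material”.

The simulation gives an order of 0.98 and a share of 32.6%.

    free catalyst + starting material ⇌ catalyst-substrate complex, settled at all times (1.660 L mol⁻¹)
    catalyst-substrate complex + free catalyst → target + 2 free catalyst (4.860 × 10⁵ L mol⁻¹ min⁻¹)
    free catalyst → spent catalyst (0.06900 min⁻¹)
    2 free catalyst ⇌ resting dimer, settled at all times (3280 L mol⁻¹)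

Sunday's run stands at 32.6% at 47 min because free catalyst passes into spent catalyst. The fading time turns that share into the share at an unfaded pace:

depth 0.395, unfaded depth 1.11, share 67.0%

Sunday's run without that passing reaches 63.4%.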